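## Structural features

The target is a 6,7-seco-ent-kaurane. Ring A (C1–C5, C10) is joined only through the single bond C9–C10 to a bicyclo[3.2.1]octane, in which the six-membered ring C (C8, C9, C11–C14) and the five-membered ring D (C8, C13–C16) share C8, C14 and C13. Ring A carries three contiguous stereocentres: C4 (CH3, CO2H = C19), C5 (H, CO2H = C6) and C10 (CH3, C9), with C19 and C6 cis and C9 trans to both. In the bicycle, C9 (H) lies between the aldehyde-bearing quaternary C8 and the C11 ketone, and C13 is the second bridgehead, so C10–C9–C8 is a quaternary–tertiary–quaternary run across a freely rotating bond. Fragile points are the C9 hydrogen alpha to the ketone, the 1,4-related C7 aldehyde and C11 ketone (furan formation, aldol), the acid-labile 16-methylene, and the cis-diacid, which closes to an anhydride or, at lower oxidation level, to a lactone. The real difficulty is to relay the absolute configuration of ring A to C8, C9 and C13 without ring B, while keeping the oxidation levels of C6, C7, C11 and C19 apart. The key step exploits the fact that, with C5 trigonal and C19 and C9 taken as like carbon arms, C4 and C10 are related by a twofold axis through C5 and C2 of ring A.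

## Logic of the disconnections

**40 from 38.** The two O–C(CH3)3 bonds are cut last (through 39). Alkyl–oxygen cleavage does not depend on access to the shielded acyl carbons, but it demands conditions that spare the 16-methylene, the aldehyde and C9–H.

**38 from 37.** C8–C15 is cut, opening ring D. The bond can only form on the face of ring C that carries the C13 arm, so C8 is fixed by geometry. The forward step must not epimerise C9.

**37 from 36.** The C–Cl bond is removed. This leaves an isopropenyl group that tolerates all earlier steps; the demand is a chlorination that spares two carbonyl groups.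

**36 from 32 and 33 (through 34 and 35).** C7–C8 is cut. C8 is the free beta-carbon of an enone, so C7 can come from a one-carbon formyl-anion equivalent without hydride chemistry.

**32 from 30 (through 31).** The C8=C9 bond of ring C is cut to a 1,5-keto aldehyde. Only closure through C9 gives a six-membered ring, so the hindered C9 is forced to react.

**30 from 28 and 29.** C13–C16 is cut. C13 is four bonds from the nearest stereocentre, so it needs a catalyst; everything else in the bicycle is then derived from it.

**28 from 26 and 27; 26 from 23 and 24.** The C12=C13 double bond is cut twice (metathesis, then methylenation). This needs kinetic enolisation of 23 at the methyl group and esters inert to ruthenium carbenes.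

**23 from 21; 21 from 20; 20 from 17 and 18 (through 19).** Ester protection and an oxidation-level change come off, and then C9–C11 is cut. C9 must change from a formyl carbon to a methylene alpha to the ketone while C19 stays masked.

**17 from 15 (through 16).** Both arm C=C bonds are cut, and the C19–O bond of the five-membered acyl lactol is opened. Reversible ring–chain closure picks the formyl group cis to C6 and so names the arms C19 and C9. The demand is thermodynamic control, because a trans-fused ring is strained but not impossible.

**15 from 14; 14 from 13; 13 from 11 and 12.** C5–C6 is cut. Because of the twofold axis, C5 is not stereogenic at this stage, so the one-carbon homologation needs no facial control, only access to a doubly neopentyl ketone.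

**11 from 10.** Double-bond migration; alkene geometry is irrelevant.

**10 from 8 (through 9).** C4–C19 and C9–C10 are cut. Both quaternary centres come from one catalyst, and 8 is used as the unseparated diastereomer mixture.

**8 from 6 and 7; 6 from 4 and 5; 4 from 3; 3 from 1 and 2.** Two C–CH3 bonds, one C–acyl bond and the ring bond are cut. The acylation must go on carbon, which the dianion of 4 secures.

## Other disconnections considered

**Alternative 1:** The cut is C9–C10 and C8–C15, with a temporary C5–C7 bond. A Lewis acid (Sc(OTf)3 or BF3·OEt2) would close dienone A2 by conrotation, and the allylsilane would trap the oxyallyl cation at C8 to give A1.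
- In favour: one operation makes the C9–C10 bond, the C8 quaternary centre, ring D and the 16-methylene. In bond economy this is better than the chosen plan, and C9/C10 are related inside a ring, which is at least its equal.
- Against: C10 is created in the cascade, so the twofold symmetry of ring A is not used, and C4 alone must steer the torquoselectivity from a distance. The C5–C7 ring must then be cleaved in the presence of the 16-methylene, C5 must gain H and C6 with control, and C7 and C11 must change oxidation level.
- Comparison: fewer steps to the skeleton, but probably more after it; stereocontrol of ring A is weaker than with the double allylation.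

**Alternative 2:** The cut is C8–C9 and C12–C13. The enamine of A5 with a chiral primary amine–thiourea would add to C9 of A4; pivalate loss and addition of the ketone enol to C12 would give A3.
- In favour: ring C and the C8 quaternary centre form convergently in one step, and nitro and ketone are direct precursors of the C11 ketone and the 16-methylene. This is clearly better in step economy than the six steps the chosen plan spends on rings C and D.
- Against: C9 of A4 is a neopentyl beta-carbon and the enamine is alpha-branched. The catalyst must override the face of C9 that C20 and C6 leave open, which leads to the wrong C9. The lactone keeps C6 at the alcohol level, so a late oxidation beside the C7 aldehyde is needed.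
- Comparison: mechanistically elegant and shorter, but it rests on double stereodifferentiation at the most hindered bond. The chosen plan sets C13 remotely by catalyst and derives C8 and C9 from it.

**Alternative 3:** The cut is C15–C16. Iodine–magnesium exchange on A7, then copper and BF3·OEt2, would open the oxetane CH2 on the face of the alkenyl metal and give A6.
- In favour: C8 is fixed by reach alone, which is the same logic as, and equal to, the chosen ring D closure. C7 arrives as CH2OH, which is better than the nitro route to the aldehyde.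
- Against: the difficulty moves into A7, whose ring C already needs the C8–C9 bond beside two quaternary carbons and the C9/C13 trans relation. Opening at a neopentyl CH2 is slow, BF3 endangers the ketal, and two shielded methyl esters must be hydrolysed at the end beside an epimerisable C9.
- Comparison: similar length, with the hardest bond left unsolved.

Key step: step 5

**Remarks on the chemistry (assumptions, one line each)**

- ent-Kaurane numbering is used for all intermediates; 8 and 10 were checked atom by atom against 40, and (2S,6S)-10 carries the C4 and C10 configuration of 40.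
- A trans-fused five-membered lactol or lactone on ring A is strained but accessible, so the arms are differentiated under equilibrating conditions and not by assumed impossibility.
- A C5 methylene would not survive cleavage of the arms, and a C5 ketone between two carboxyl groups would be a double beta-keto acid; therefore C6 is brought in as an epoxide before the arms are cleaved.
- The Wittig salt 18 is treated as a purchasable reagent.
- Deliberately open centres: C19 in 16, 17, 19 and 20; C8 in 34–37 (C9 is drawn as the favoured epimer).

## Steps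

Step 1
Reactants: 1 pimelic acid; 2 allyl alcohol
Product: 3 diallyl heptanedioate
Conditions: 2 (excess), TsOH·H2O (cat.), toluene, reflux, Dean–Stark
Reagents that add atoms: allyl alcohol, C=CCO
Why: Fischer esterification driven by azeotropic removal of water; no stereocentre.

Step 2
Reactants: 3 diallyl heptanedioate
Product: 4 allyl 2-oxocyclohexane-1-carboxylate
Conditions: NaH, THF, reflux; then AcOH
Reagents that add atoms: none
Why: Dieckmann cyclisation to the six-membered beta-keto ester, pulled forward by formation of its enolate.

Step 3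
Reactants: 4 allyl 2-oxocyclohexane-1-carboxylate; 5 allyl chloroformate
Product: 6 diallyl 2-oxocyclohexane-1,3-dicarboxylate
Conditions: LDA (2.2 equiv), THF, −78 to 0 °C; 5, −78 °C; aq. HCl
Reagents that add atoms: allyl chloroformate, C=CCOC(=O)Cl
Why: Acylation of the beta-keto ester dianion at its carbanionic gamma-carbon (C3); the monoanion would be acylated on oxygen.

Step 4
Reactants: 6 diallyl 2-oxocyclohexane-1,3-dicarboxylate; 7 iodomethane
Product: 8 diallyl 1,3-dimethyl-2-oxocyclohexane-1,3-dicarboxylate (racemic plus meso)
Conditions: K2CO3, acetone, 50 °C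
Reagents that add atoms: iodomethane, CI
Why: Double C-methylation of the two doubly activated carbons; the diastereomer mixture is acceptable because both centres are erased in step 5.

Step 5
Reactants: 8 diallyl 1,3-dimethyl-2-oxocyclohexane-1,3-dicarboxylate
Product: 10 (2S,6S)-2,6-dimethyl-2,6-di(prop-2-en-1-yl)cyclohexan-1-one, via mono-allylated keto ester 9 (not isolated)
Conditions: Pd2(dba)3 (zerovalent palladium, 2.5 mol%), (S)-t-Bu-PHOX (6.5 mol%), THF, 25 to 40 °C
Reagents that add atoms: none
Why: Zerovalent palladium ionises one allyl ester to a pi-allyl palladium carboxylate, carbon dioxide is lost, and the resulting palladium enolate couples with the allyl fragment inside the chiral ligand sphere; the sequence repeats on 9. The closest known reaction type is the enantioconvergent decarboxylative allylic alkylation of alpha-quaternary allyl beta-keto esters, including its double version on cyclic bis(beta-keto esters). No ring is closed; the bonds formed are C4–C19 and C9–C10, each to an allyl CH2. Each new quaternary centre is set by the ligand-controlled face of a planar enolate, so the configurations present in 8 play no part. The (S)-ligand, which gives (S)-2-allyl-2-methylcyclohexanone from the parent ester, should give S at both centres. The step needs the C2 isomer over the meso isomer, which requires the second allylation to be reagent-controlled as well; the distant first quaternary centre should bias it little. Because the minor enantiomeric pathway is diverted mainly into the meso compound, the C2 product should be formed with amplified enantiopurity.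

Step 6
Reactants: 10 (2S,6S)-2,6-dimethyl-2,6-di(prop-2-en-1-yl)cyclohexan-1-one
Product: 11 (2S,6S)-2,6-dimethyl-2,6-di[(1E)-prop-1-en-1-yl]cyclohexan-1-one
Conditions: RuHCl(CO)(PPh3)3 (5 mol%), toluene, 80 °C
Reagents that add atoms: none
Why: Ruthenium hydride addition–elimination moves each terminal alkene to the more stable internal position; the quaternary carbons block further migration and the geometry is irrelevant.

Step 7
Reactants: 11 (2S,6S)-2,6-dimethyl-2,6-di[(1E)-prop-1-en-1-yl]cyclohexan-1-one; 12 trimethylsulfonium iodide
Product: 13 (4S,8S)-4,8-dimethyl-4,8-di[(1E)-prop-1-en-1-yl]-1-oxaspiro[2.5]octane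
Conditions: 12, n-BuLi, THF, −10 to 25 °C
Reagents that add atoms: trimethylsulfonium iodide, C[S+](C)C.[I-]
Why: Corey–Chaykovsky epoxidation; the small ylide adds to the non-enolisable ketone, and C5 remains non-stereogenic because C4 and C10 are identical arms.

Step 8
Reactants: 13 (4S,8S)-4,8-dimethyl-4,8-di[(1E)-prop-1-en-1-yl]-1-oxaspiro[2.5]octane
Product: 14 (2S,6S)-2,6-dimethyl-2,6-di[(1E)-prop-1-en-1-yl]cyclohexane-1-carbaldehyde
Conditions: BF3·OEt2 (0.5 equiv), CH2Cl2, −78 to −30 °C
Reagents that add atoms: none
Why: Meinwald rearrangement: opening at the tertiary C5 with hydride shift from C6 gives the aldehyde; C5 now bears H and C6 and is still not a stereocentre.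

Step 9
Reactants: 14 (2S,6S)-2,6-dimethyl-2,6-di[(1E)-prop-1-en-1-yl]cyclohexane-1-carbaldehyde
Product: 15 (2S,6S)-2,6-dimethyl-2,6-di[(1E)-prop-1-en-1-yl]cyclohexane-1-carboxylic acid
Conditions: NaClO2, NaH2PO4, 2-methylbut-2-ene, t-BuOH/H2O, 0 to 25 °C
Reagents that add atoms: sodium chlorite, [Na+].[O-]Cl=O
Why: Pinnick oxidation works on shielded aldehydes, and the scavenger protects the alkenes; C6 reaches the acid level before any lactone can form.

Step 10
Reactants: 15 (2S,6S)-2,6-dimethyl-2,6-di[(1E)-prop-1-en-1-yl]cyclohexane-1-carboxylic acid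
Product: 17 ring A methyl pseudo-ester [C6(=O)–O–C19H(OCH3) cis-fused at C4–C5; C10 bears CH3 and CHO (C9)], via cis-fused acyl lactol 16 (not isolated)
Conditions: O3, CH2Cl2/MeOH, −78 °C; Me2S; then PPTS (cat.), MeOH, 25 °C
Reagents that add atoms: ozone, [O-][O+]=O; methanol, CO
Why: Ozonolysis cleaves both arms to formyl groups; reversible ring–chain tautomerism then collects the less strained cis-fused five-membered acyl lactol, which is locked as the pseudo-ester. This closure makes C5 stereogenic with C6 cis to C19 and leaves the trans formyl group (C9) free.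

Step 11
Reactants: 17 ring A methyl pseudo-ester; 18 (1-methoxyethyl)triphenylphosphonium chloride
Product: 20 ring A keto pseudo-acid [C6(=O)–O–C19H(OH); C10 bears CH3 and CH2C(=O)CH3], via methyl enol ether 19 (not isolated)
Conditions: 18, KHMDS, THF, −78 to 0 °C; then 2 M HCl, THF, 45 °C
Reagents that add atoms: (1-methoxyethyl)triphenylphosphonium chloride, COC(C)[P+](c1ccccc1)(c1ccccc1)c1ccccc1.[Cl-]; water, O
Why: Wittig reaction of the alpha-alkoxy ylide with the non-enolisable neopentyl aldehyde, then acid hydrolysis of the enol ether, turns C9 into a methylene and adds C11 (ketone) and C12; the same acid returns the pseudo-ester to the pseudo-acid.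

Step 12
Reactants: 20 ring A keto pseudo-acid
Product: 21 keto diacid [ring A with C4 (CH3, CO2H), C5 (H, CO2H), C10 (CH3, CH2C(=O)CH3), configured as in 40]
Conditions: CrO3, H2SO4, acetone/H2O, 0 °C
Reagents that add atoms: water, O
Why: Jones oxidation of the lactol C–H gives the cyclic anhydride, which hydrolyses on work-up; C19 reaches the acid level with C4, C5 and C10 untouched.

Step 13
Reactants: 21 keto diacid; 22 2-methylprop-1-ene
Product: 23 di-tert-butyl ester of 21
Conditions: 22 (excess), H2SO4 (cat.), CH2Cl2, 25 °C, sealed vessel
Reagents that add atoms: 2-methylprop-1-ene, C=C(C)C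
Why: Acid-catalysed addition of the carboxylic acids to the alkene forms the esters at oxygen, so the shielding of the C19 and C6 acyl carbons does not matter.

Step 14
Reactants: 23 di-tert-butyl ester of 21; 24 N,N-dimethylmethyleneiminium iodide
Product: 26 vinyl ketone [C10–CH2–C(=O)–CH=CH2], via Mannich base 25 (not isolated)
Conditions: LDA, THF, −78 °C; 24, −78 to 0 °C; then iodomethane (7); then aq. NaHCO3, 25 °C
Reagents that add atoms: N,N-dimethylmethyleneiminium iodide, C[N+](C)=C.[I-]
Why: Kinetic deprotonation takes the methyl group (C12), not the neopentyl C9; Mannich reaction, quaternisation and elimination give the enone.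

Step 15
Reactants: 26 vinyl ketone; 27 4,4-diethoxybut-1-ene
Product: 28 (E)-enone acetal [C10–CH2–C(=O)–CH=CH–CH2–CH(OEt)2]
Conditions: 27 (3 equiv), second-generation Grubbs catalyst RuCl2(=CHPh)(H2IMes)(PCy3) (5 mol%), CH2Cl2, 40 °C
Reagents that add atoms: 4,4-diethoxybut-1-ene, C=CCC(OCC)OCC
Why: Cross-metathesis of an electron-poor enone with an unhindered terminal alkene should be selective for the E cross product; it brings in C13, C14 and C8 (masked aldehyde).

Step 16
Reactants: 28 (E)-enone acetal; 29 4,4,5,5-tetramethyl-2-(prop-1-en-2-yl)-1,3,2-dioxaborolane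
Product: 30 (13S)-isopropenyl keto acetal
Conditions: 29, [Rh(OH)((R)-binap)]2 (3 mol% monovalent rhodium), KOH (cat.), dioxane/H2O, 50 °C
Reagents that add atoms: 4,4,5,5-tetramethyl-2-(prop-1-en-2-yl)-1,3,2-dioxaborolane, CC(=C)B1OC(C)(C)C(C)(C)O1
Why: Hayashi–Miyaura 1,4-addition of the alkenyl–rhodium species to the enone face selected by the ligand sets C13 by catalyst alone, since the nearest stereocentre is four bonds away. The (R)-ligand is the one the accepted quadrant model assigns to this face of an (E)-enone; the antipode would be used if the sense were opposite.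

Step 17
Reactants: 30 (13S)-isopropenyl keto acetal
Product: 32 ring C enone [2-(ring A)-5-isopropenylcyclohex-2-en-1-one: C11=O, C8=C9], via keto aldehyde 31 (not isolated)
Conditions: PPTS, acetone/H2O, 50 °C; then pyrrolidine, AcOH (cat.), toluene, 60 °C
Reagents that add atoms: none
Why: Acetal hydrolysis frees the C8 aldehyde, and the amine-catalysed intramolecular aldol condensation can only close a six-membered ring through C9 (all other modes give four-membered rings), giving the conjugated enone.

Step 18
Reactants: 32 ring C enone; 33 nitromethane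
Product: 34 nitro ketone [C8 bears CH2NO2]
Conditions: 33 (10 equiv), DBU, MeCN, 40 °C
Reagents that add atoms: nitromethane, C[N+](=O)[O-]
Why: Michael addition of the nitronate to the unsubstituted beta-carbon C8 brings in C7 as a formyl-anion equivalent; C8 and C9 need no control here because both remain epimerisable.

Step 19
Reactants: 34 nitro ketone
Product: 36 keto aldehyde [C8 bears CHO (C7)], via sodium nitronate 35 (not isolated)
Conditions: NaOMe, MeOH, 0 °C; then TiCl3 (trivalent titanium), NH4OAc, THF/H2O, 25 °C
Reagents that add atoms: water, O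
Why: Reductive Nef reaction at near-neutral pH converts CH2NO2 into CHO without hydride; in the basic first stage C9 should equilibrate to the epimer with ring A equatorial and trans to the equatorial C13 substituent.

Step 20
Reactants: 36 keto aldehyde
Product: 37 allylic chloride [C13 bears C(=CH2)CH2Cl]
Conditions: Ca(OCl)2, CO2 (solid), CH2Cl2/H2O, 0 °C
Reagents that add atoms: calcium hypochlorite, [Ca+2].[O-]Cl.[O-]Cl
Why: Ene-type allylic chlorination by hypochlorous acid at the electron-rich 1,1-disubstituted alkene; at this buffered pH the carbonyl groups are not enolised.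

Step 21
Reactants: 37 allylic chloride
Product: 38 di-tert-butyl 7,11-dioxo-6,7-seco-ent-kaur-16-ene-6,19-dioate
Conditions: Pd(PPh3)4 (zerovalent palladium, 5 mol%), pyrrolidine (30 mol%), Et3N, THF, 25 to 40 °C; aq. NH4Cl
Reagents that add atoms: none
Why: Tsuji–Trost alpha-allylation of an aldehyde through its enamine: the amine condenses only with the aldehyde, palladium ionises the chloride to a symmetrical 2-substituted pi-allyl, and C8 attacks a terminus in a five-membered closure that forms C8–C15, ring D and the 16-methylene. The C13 arm reaches C8 only from its own face, so C15 enters cis to C16 and C7 ends cis to C10; the closure needs that arm axial, which makes the C9 epimer with ring A trans to it (axial, relieved of allylic strain against the exocyclic enamine) the productive one under non-epimerising conditions.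

Step 22
Reactants: 38 di-tert-butyl 7,11-dioxo-6,7-seco-ent-kaur-16-ene-6,19-dioate
Product: 40 7,11-dioxo-6,7-seco-ent-kaur-16-ene-6,19-dioic acid (CNP0408869.1), via bis(trimethylsilyl) ester 39 (not isolated)
Conditions: TMSOTf, 2,6-lutidine, CH2Cl2, 0 °C; then pH 4 buffer
Reagents that add atoms: none
Why: Silyl triflate dealkylation of tert-butyl esters by O-silylation and loss of the tert-butyl cation is independent of shielding at the acyl carbons; the lutidine buffer should spare the 16-methylene, the aldehyde and C9–H, and work-up hydrolyses the silyl esters.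

## Compound list

1 | pimelic acid | OC(=O)CCCCCC(=O)O | starting material
2 | allyl alcohol | C=CCO | starting material
3 | diallyl heptanedioate | C=CCOC(=O)CCCCCC(=O)OCC=C | intermediate
4 | allyl 2-oxocyclohexane-1-carboxylate | C=CCOC(=O)C1CCCCC1=O | intermediate
5 | allyl chloroformate | C=CCOC(=O)Cl | starting material
6 | diallyl 2-oxocyclohexane-1,3-dicarboxylate | C=CCOC(=O)C1CCCC(C(=O)OCC=C)C1=O | intermediate
7 | iodomethane | CI | starting material
8 | diallyl 1,3-dimethyl-2-oxocyclohexane-1,3-dicarboxylate (racemic plus meso) | C=CCOC(=O)C1(C)CCCC(C)(C(=O)OCC=C)C1=O | intermediate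
9 | allyl (3S)-1,3-dimethyl-2-oxo-3-(prop-2-en-1-yl)cyclohexane-1-carboxylate (C1 epimers) | C=CC[C@]1(C)CCCC(C)(C(=O)OCC=C)C1=O | intermediate (not isolated)
10 | (2S,6S)-2,6-dimethyl-2,6-di(prop-2-en-1-yl)cyclohexan-1-one | C=CC[C@]1(C)CCC[C@@](C)(CC=C)C1=O | intermediate
11 | (2S,6S)-2,6-dimethyl-2,6-di[(1E)-prop-1-en-1-yl]cyclohexan-1-one | C/C=C/[C@]1(C)CCC[C@@](C)(/C=C/C)C1=O | intermediate
12 | trimethylsulfonium iodide | C[S+](C)C.[I-] | starting material
13 | (4S,8S)-4,8-dimethyl-4,8-di[(1E)-prop-1-en-1-yl]-1-oxaspiro[2.5]octane | C/C=C/[C@]1(C)CCC[C@@](C)(/C=C/C)C12CO2 | intermediate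
14 | (2S,6S)-2,6-dimethyl-2,6-di[(1E)-prop-1-en-1-yl]cyclohexane-1-carbaldehyde | C/C=C/[C@]1(C)CCC[C@@](C)(/C=C/C)C1C=O | intermediate
15 | (2S,6S)-2,6-dimethyl-2,6-di[(1E)-prop-1-en-1-yl]cyclohexane-1-carboxylic acid | C/C=C/[C@]1(C)CCC[C@@](C)(/C=C/C)C1C(=O)O | intermediate
16 | ring A acyl lactol: gamma-lactone C6(=O)–O–C19H(OH) cis-fused at C4–C5, C10 with CH3 and CHO (C19 anomers) | O=C[C@]1(C)CCC[C@@]2(C)C(O)OC(=O)[C@@H]12 | intermediate (not isolated)
17 | ring A methyl pseudo-ester: as 16 with C19H(OCH3) | O=C[C@]1(C)CCC[C@@]2(C)C(OC)OC(=O)[C@@H]12 | intermediate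
18 | (1-methoxyethyl)triphenylphosphonium chloride | COC(C)[P+](c1ccccc1)(c1ccccc1)c1ccccc1.[Cl-] | starting material
19 | methyl enol ether: as 17 with C10–CH=C(OCH3)CH3 | COC(C)=C[C@]1(C)CCC[C@@]2(C)C(OC)OC(=O)[C@@H]12 | intermediate (not isolated)
20 | ring A keto pseudo-acid: as 16 with C10–CH2C(=O)CH3 | CC(=O)C[C@]1(C)CCC[C@@]2(C)C(O)OC(=O)[C@@H]12 | intermediate
21 | keto diacid: 1,3-dimethyl-3-(2-oxopropyl)cyclohexane-1,2-dicarboxylic acid, C4, C5, C10 as in 40 | CC(=O)C[C@]1(C)CCC[C@@](C)(C(=O)O)[C@H]1C(=O)O | intermediate
22 | 2-methylprop-1-ene | C=C(C)C | starting material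
23 | di-tert-butyl ester of 21 | CC(=O)C[C@]1(C)CCC[C@@](C)(C(=O)OC(C)(C)C)[C@H]1C(=O)OC(C)(C)C | intermediate
24 | N,N-dimethylmethyleneiminium iodide | C[N+](C)=C.[I-] | starting material
25 | Mannich base: as 23 with C10–CH2C(=O)CH2CH2N(CH3)2 | CN(C)CCC(=O)C[C@]1(C)CCC[C@@](C)(C(=O)OC(C)(C)C)[C@H]1C(=O)OC(C)(C)C | intermediate (not isolated)
26 | vinyl ketone: as 23 with C10–CH2C(=O)CH=CH2 | C=CC(=O)C[C@]1(C)CCC[C@@](C)(C(=O)OC(C)(C)C)[C@H]1C(=O)OC(C)(C)C | intermediate
27 | 4,4-diethoxybut-1-ene | C=CCC(OCC)OCC | starting material
28 | (E)-enone acetal: C10–CH2C(=O)CH=CHCH2CH(OEt)2 | CCOC(OCC)C/C=C/C(=O)C[C@]1(C)CCC[C@@](C)(C(=O)OC(C)(C)C)[C@H]1C(=O)OC(C)(C)C | intermediate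
29 | 4,4,5,5-tetramethyl-2-(prop-1-en-2-yl)-1,3,2-dioxaborolane | CC(=C)B1OC(C)(C)C(C)(C)O1 | starting material
30 | (13S)-isopropenyl keto acetal | CCOC(OCC)C[C@H](C(C)=C)CC(=O)C[C@]1(C)CCC[C@@](C)(C(=O)OC(C)(C)C)[C@H]1C(=O)OC(C)(C)C | intermediate
31 | keto aldehyde: as 30 with C8 as CHO | O=CC[C@H](C(C)=C)CC(=O)C[C@]1(C)CCC[C@@](C)(C(=O)OC(C)(C)C)[C@H]1C(=O)OC(C)(C)C | intermediate (not isolated)
32 | ring C enone: 2-(ring A)-5-isopropenylcyclohex-2-en-1-one | CC(=C)[C@H]1CC=C(C(=O)C1)[C@]2(C)CCC[C@@](C)(C(=O)OC(C)(C)C)[C@H]2C(=O)OC(C)(C)C | intermediate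
33 | nitromethane | C[N+](=O)[O-] | starting material
34 | nitro ketone: C8 with CH2NO2 (C8 epimers; C9 trans to C13) | CC(=C)[C@@H]1CC(=O)[C@H](C(C[N+](=O)[O-])C1)[C@]2(C)CCC[C@@](C)(C(=O)OC(C)(C)C)[C@H]2C(=O)OC(C)(C)C | intermediate
35 | sodium nitronate of 34 | CC(=C)[C@@H]1CC(=O)[C@H](C(C=[N+]([O-])[O-])C1)[C@]2(C)CCC[C@@](C)(C(=O)OC(C)(C)C)[C@H]2C(=O)OC(C)(C)C.[Na+] | intermediate (not isolated)
36 | keto aldehyde: C8 with CHO (C8 epimers; C9 trans to C13) | CC(=C)[C@@H]1CC(=O)[C@H](C(C=O)C1)[C@]2(C)CCC[C@@](C)(C(=O)OC(C)(C)C)[C@H]2C(=O)OC(C)(C)C | intermediate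
37 | allylic chloride: as 36 with C13–C(=CH2)CH2Cl | ClCC(=C)[C@@H]1CC(=O)[C@H](C(C=O)C1)[C@]2(C)CCC[C@@](C)(C(=O)OC(C)(C)C)[C@H]2C(=O)OC(C)(C)C | intermediate
38 | di-tert-butyl 7,11-dioxo-6,7-seco-ent-kaur-16-ene-6,19-dioate | C=C1C[C@]2(C=O)C[C@H]1CC(=O)[C@H]2[C@]1(C)CCC[C@@](C)(C(=O)OC(C)(C)C)[C@H]1C(=O)OC(C)(C)C | intermediate
39 | bis(trimethylsilyl) 7,11-dioxo-6,7-seco-ent-kaur-16-ene-6,19-dioate | C=C1C[C@]2(C=O)C[C@H]1CC(=O)[C@H]2[C@]1(C)CCC[C@@](C)(C(=O)O[Si](C)(C)C)[C@H]1C(=O)O[Si](C)(C)C | intermediate (not isolated)
40 | 7,11-dioxo-6,7-seco-ent-kaur-16-ene-6,19-dioic acid (CNP0408869.1) | C=C1C[C@]2(C=O)C[C@H]1CC(=O)[C@H]2[C@]1(C)CCC[C@@](C)(C(=O)O)[C@H]1C(=O)O | target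

## Step count and least certain steps

Total step count: 22. Longest linear sequence: 22 steps (1 to 40; 5, 7, 12, 18, 22, 24, 27, 29 and 33 are purchased).

**Step 5 (key step).** The second allylation may be partly steered by the first quaternary centre, and ionisation of the more hindered second ester may be slow; both would erode the C2-to-meso ratio. The meso isomer would have to be removed later, for example at the crystalline acid 15.
Fallback, from 4 back to 10, with the two centres set one at a time: methylation of 4 gives allyl 1-methyl-2-oxocyclohexane-1-carboxylate F1. Decarboxylative allylation with the same catalyst gives (S)-2-methyl-2-(prop-2-en-1-yl)cyclohexan-1-one F2. Methylation at the only enolisable carbon gives (2S)-2,6-dimethyl-2-(prop-2-en-1-yl)cyclohexan-1-one F3. O-Acylation of its enolate with 5 gives allyl (6S)-2,6-dimethyl-6-(prop-2-en-1-yl)cyclohex-1-en-1-yl carbonate F4, whose catalyst-controlled decarboxylative allylation returns to 10.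

**Step 7.** The ylide may fail to add to the doubly neopentyl ketone and decompose instead.
Fallback, from 11 back to 15: methylenation with Cp2Ti(CH3)2 gives (2S,6S)-1,3-dimethyl-2-methylidene-1,3-di[(1E)-prop-1-en-1-yl]cyclohexane F5. Hydroboration with 9-BBN, selective for the terminal carbon of the 1,1-disubstituted alkene over the internal neopentyl alkenes, then oxidation gives [(2S,6S)-2,6-dimethyl-2,6-di[(1E)-prop-1-en-1-yl]cyclohexyl]methanol F6. Oxidation with TEMPO and PhI(OAc)2 in aqueous MeCN returns to 15.

**Step 10.** Ring–chain closure may select the cis formyl group incompletely, or the free C9 aldehyde may be acetalised, which would blur the distinction between the arms.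
Fallback, from 15 back to 20, marking the cis arm by an irreversible 5-exo closure before any cleavage: iodolactonisation (I2, NaHCO3, MeCN) gives the cis-fused iodolactone F7. Ozonolysis of the remaining arm gives the iodolactone aldehyde F8. The Wittig–hydrolysis sequence of step 11 gives the iodolactone methyl ketone F9. Zinc in AcOH regenerates the acid and the cis alkene as the propenyl keto acid F10, and ozonolysis returns to 20.

**Step 16.** Transmetalation of the 1,1-disubstituted alkenyl boron reagent may be slow, protodeboronation may compete, and facial selectivity may be insufficient.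
Fallback, from 23 back to 31: kinetic silylation (LDA, TMSCl) gives the trimethylsilyl enol ether F11. An imidazolidinone-catalysed Mukaiyama–Michael addition to (E)-4-methylpenta-2,4-dienal sets C13 and delivers 31 directly; the second stage of step 17 then closes ring C.

**Step 21.** Enamine formation and attack at the fully substituted alpha-carbon may be sluggish, the amine may be allylated, or C9 may epimerise before closure and lead into the C9-epimeric bicycle. The preceding chlorination (step 20) may also touch the aldehyde.
Fallback, from 36 back to 38, avoiding both 37 and base: TBSCl and DBU give the tert-butyldimethylsilyl enol ether F12 of the aldehyde. Oxidative cyclisation with Pd(OAc)2 (divalent palladium) in DMSO under O2 joins C8 to the terminal carbon of the isopropenyl group, and beta-hydride loss from the methyl group gives the 16-methylene of 38.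

## Further compounds

F1 | step 5 | allyl 1-methyl-2-oxocyclohexane-1-carboxylate | C=CCOC(=O)C1(C)CCCCC1=O
F2 | step 5 | (S)-2-methyl-2-(prop-2-en-1-yl)cyclohexan-1-one | C=CC[C@]1(C)CCCCC1=O
F3 | step 5 | (2S)-2,6-dimethyl-2-(prop-2-en-1-yl)cyclohexan-1-one (C6 epimers) | C=CC[C@]1(C)CCCC(C)C1=O
F4 | step 5 | allyl (6S)-2,6-dimethyl-6-(prop-2-en-1-yl)cyclohex-1-en-1-yl carbonate | C=CC[C@]1(C)CCCC(C)=C1OC(=O)OCC=C
F5 | step 7 | (2S,6S)-1,3-dimethyl-2-methylidene-1,3-di[(1E)-prop-1-en-1-yl]cyclohexane | C/C=C/[C@]1(C)CCC[C@@](C)(/C=C/C)C1=C
F6 | step 7 | [(2S,6S)-2,6-dimethyl-2,6-di[(1E)-prop-1-en-1-yl]cyclohexyl]methanol | C/C=C/[C@]1(C)CCC[C@@](C)(/C=C/C)C1CO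
F7 | step 10 | cis-fused iodolactone: C6(=O)–O–C19H(CHICH3) at C4–C5, C10 with CH3 and (E)-propenyl | C/C=C/[C@]1(C)CCC[C@@]2(C)C(C(I)C)OC(=O)[C@@H]12
F8 | step 10 | iodolactone aldehyde: as F7 with C10–CHO | O=C[C@]1(C)CCC[C@@]2(C)C(C(I)C)OC(=O)[C@@H]12
F9 | step 10 | iodolactone methyl ketone: as F7 with C10–CH2C(=O)CH3 | CC(=O)C[C@]1(C)CCC[C@@]2(C)C(C(I)C)OC(=O)[C@@H]12
F10 | step 10 | propenyl keto acid: ring A with C4 (CH3, propenyl), C5 (H, CO2H), C10 (CH3, CH2C(=O)CH3) | CC(=O)C[C@]1(C)CCC[C@@](C)(/C=C/C)[C@H]1C(=O)O
F11 | step 16 | trimethylsilyl enol ether of 23 at C11–C12 | C=C(O[Si](C)(C)C)C[C@]1(C)CCC[C@@](C)(C(=O)OC(C)(C)C)[C@H]1C(=O)OC(C)(C)C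
F12 | step 21 | tert-butyldimethylsilyl enol ether of the C7 aldehyde of 36 | CC(=C)[C@@H]1CC(=O)[C@H](C(=CO[Si](C)(C)C(C)(C)C)C1)[C@]2(C)CCC[C@@](C)(C(=O)OC(C)(C)C)[C@H]2C(=O)OC(C)(C)C
A1 | alternative 1 | tetracyclic trimethylsilyl enol ether with the temporary C5–C7 ring, C11 silyl ether and 16-methylene | C=C1C[C@]2(C3O[Si](C)(C)C)C[C@H]1C[C@H](O[Si](C)(C)C(C)(C)C)[C@H]2[C@]1(C)CCC[C@@](C)(C(=O)OC)C1=3
A2 | alternative 1 | cross-conjugated dienone C10=C5–C7(=O)–C8=C9 with C11 silyl ether and C13 2-[(trimethylsilyl)methyl]vinyl group | C[Si](C)(C)CC(=C)[C@H]1CC(=C[C@@H](O[Si](C)(C)C(C)(C)C)C1)C(=O)C1=C(C)CCC[C@@]1(C)C(=O)OC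
A3 | alternative 2 | 11-nitro-16-oxo bicyclo[3.2.1]octane C7 aldehyde on the ring A 19,6-lactone | O=C1C[C@]2(C=O)C[C@H]1C[C@@H]([N+](=O)[O-])[C@H]2[C@]1(C)CCC[C@@](C)(C(=O)OC3)[C@H]13
A4 | alternative 2 | nitroallyl pivalate C9=C11(NO2)–C12H2–OPiv on C10 of the ring A 19,6-lactone | CC(C)(C)C(=O)OCC(=C[C@]1(C)CCC[C@@]2(C)C(=O)OC[C@@H]12)[N+](=O)[O-]
A5 | alternative 2 | 3-oxocyclopentane-1-carbaldehyde | O=CC1CCC(=O)C1
A6 | alternative 3 | C7 hydroxymethyl, C11 dioxolane, 16-methylene bicyclo[3.2.1]octane dimethyl ester | C=C1C[C@]2(CO)C[C@H]1CC3(OCCO3)[C@H]2[C@]1(C)CCC[C@@](C)(C(=O)OC)[C@H]1C(=O)OC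
A7 | alternative 3 | ring C spiro-oxetane (C8) with C13 1-iodovinyl group and C11 dioxolane, dimethyl ester | C=C(I)[C@H]1CC2(COC2)[C@@H](C3(C1)OCCO3)[C@]4(C)CCC[C@@](C)(C(=O)OC)[C@H]4C(=O)OC
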